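Ring B is cut across two opposite bonds, C7–C8 (acyl to vinyl) and C5–C10 (quaternary carbon to vinyl; eremophilane numbering). The enone carbons C8 and C10 are the two electrophilic ends of an alkynoate, and C5 and C7 flank C6, which is lent a temporary carbonyl so that both become enolisable positions of an isobutenyl ketone. In one operation KOtBu drives a Michael addition (C5 to C10, ring A, quaternary centre set from C4) and a Dieckmann closure (C7 to C8, ring B) on an acyclic keto ynoate that already holds all fifteen skeletal carbons. The C6 oxygen is later traded for the C6=C7 double bond.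

Key step: step 8

Remarks: Locants C1–C13 are eremophilane locants of the target (C3 carries the ester oxygen, C4 and C5 the ring methyl groups, C8 is the ring carbonyl, C11 the carbinol carbon). Compounds 1, 2 and 20 are taken as commercial. The centre next to the carbonyl in 8–11 (C5) is carried as an epimer mixture because step 8 planarises it. Compound 13 is drawn as the diketone but should exist mainly as an enol.

Step 1
Reactants: 1 pent-4-ynal; 2 (4S)-4-benzyl-3-propanoyl-1,3-oxazolidin-2-one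
Product: 3 (4S)-4-benzyl-3-[(2S,3R)-3-hydroxy-2-methylhept-6-ynoyl]-1,3-oxazolidin-2-one
Conditions: Bu2BOTf, iPr2NEt, CH2Cl2, −78 to 0 °C; then pH 7 buffer, MeOH, H2O2
Reagents that add atoms: none
Why: Evans syn aldol: the Z dibutylboron enolate should add through a closed chair transition state on the face remote from the benzyl group, which sets C3 (R) and C4 (S) as a syn pair.

Step 2
Reactants: 3 (4S)-4-benzyl-3-[(2S,3R)-3-hydroxy-2-methylhept-6-ynoyl]-1,3-oxazolidin-2-one
Product: 4 (2S,3R)-3-hydroxy-N-methoxy-N,2-dimethylhept-6-ynamide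
Conditions: MeNH(OMe)·HCl, AlMe3, CH2Cl2, −20 to 0 °C
Reagents that add atoms: N,O-dimethylhydroxylamine hydrochloride (CNOC.Cl)
Why: Aluminium amide transamidation, assisted by chelation of the free hydroxyl, should release the auxiliary and give the Weinreb amide without retro-aldol cleavage.

Step 3
Reactants: 4 (2S,3R)-3-hydroxy-N-methoxy-N,2-dimethylhept-6-ynamide
Product: 5 (2S,3R)-3-[(tert-butyldimethylsilyl)oxy]-N-methoxy-N,2-dimethylhept-6-ynamide
Conditions: TBSOTf, 2,6-lutidine, CH2Cl2, −78 °C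
Reagents that add atoms: tert-butyldimethylsilyl trifluoromethanesulfonate (CC(C)(C)[Si](C)(C)OS(=O)(=O)C(F)(F)F)
Why: Silyl triflate silylation protects the C3 oxygen against the organometallic, basic and hydride steps that follow.

Step 4
Reactants: 5 (2S,3R)-3-[(tert-butyldimethylsilyl)oxy]-N-methoxy-N,2-dimethylhept-6-ynamide
Product: 6 (3S,4R)-4-[(tert-butyldimethylsilyl)oxy]-3-methyloct-7-yn-2-one
Conditions: MeMgBr (3 equiv), THF, 0 °C
Reagents that add atoms: methylmagnesium bromide (C[Mg]Br)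
Why: Weinreb ketone synthesis: the chelated tetrahedral adduct stops at one addition and gives the methyl ketone on work-up (one equivalent is consumed by the alkyne C–H).

Step 5
Reactants: 6 (3S,4R)-4-[(tert-butyldimethylsilyl)oxy]-3-methyloct-7-yn-2-one
Product: 8 (3R,4R)-4-[(tert-butyldimethylsilyl)oxy]-2,3-dimethyloct-7-ynal (C2 epimers), via methyl enol ether 7 (not isolated)
Conditions: Ph3P+CH2OMe Cl−, KN(SiMe3)2, THF, −78 to 0 °C; then 2 M HCl, THF, 0 °C
Reagents that add atoms: (methoxymethyl)triphenylphosphonium chloride (COC[P+](c1ccccc1)(c1ccccc1)c1ccccc1.[Cl-]); water (O)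
Why: Wittig methoxymethylenation and acid hydrolysis of the enol ether is a one-carbon homologation that turns the ketone carbon into C5 with its methyl group and adds the formyl carbon C6.

Step 6
Reactants: 8 (3R,4R)-4-[(tert-butyldimethylsilyl)oxy]-2,3-dimethyloct-7-ynal
Product: 10 (6R,7R)-7-[(tert-butyldimethylsilyl)oxy]-2,5,6-trimethylundec-2-en-10-yn-4-one (C5 epimers), via bromomagnesium alkoxide 9 (not isolated)
Conditions: Me2C=CHMgBr (2.2 equiv), THF, −78 to 0 °C; then 1,1'-(azodicarbonyl)dipiperidine, 0 °C to rt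
Reagents that add atoms: 2-methylprop-1-enylmagnesium bromide (CC(C)=C[Mg]Br)
Why: Grignard addition to the aldehyde and in situ Mukaiyama-type oxidation of the magnesium alkoxide by the azodicarboxamide should give the isobutenyl ketone in one flask, adding C7 and C11–C13.

Step 7
Reactants: 10 (6R,7R)-7-[(tert-butyldimethylsilyl)oxy]-2,5,6-trimethylundec-2-en-10-yn-4-one
Product: 11 methyl (6R,7R)-6-[(tert-butyldimethylsilyl)oxy]-7,8,11-trimethyl-9-oxododec-10-en-2-ynoate (C8 epimers)
Conditions: PdCl2 (5 mol %), CuCl2 (2.2 equiv), NaOAc (2.2 equiv), CO (1 atm), MeOH, rt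
Reagents that add atoms: carbon monoxide ([C-]#[O+]); methanol (CO)
Why: Oxidative methoxycarbonylation of the terminal alkyne (alkynylpalladium, CO insertion, methanolysis; CuCl2 returns palladium to the divalent state) installs the ynoate under neutral conditions that the enolisable enone tolerates.

Step 8
Reactants: 11 methyl (6R,7R)-6-[(tert-butyldimethylsilyl)oxy]-7,8,11-trimethyl-9-oxododec-10-en-2-ynoate
Product: 13 (4aR,5R,6R)-6-[(tert-butyldimethylsilyl)oxy]-4a,5-dimethyl-3-(prop-1-en-2-yl)-4a,5,6,7-tetrahydronaphthalene-2,4(3H,8H)-dione, via Michael adduct 12 (not isolated)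
Conditions: KOtBu (2.5 equiv), THF (0.01 M), −20 °C to rt; then 1 M HCl
Reagents that add atoms: none
Why: KOtBu equilibrates the ketone enolates of 11, and only the cross-conjugated enolate at C5 can reach the ynoate carbon C10 through a six-membered transition state (6-exo-dig Michael addition, ring A; attack from C7 or the γ-methyl groups would need eight- or ten-membered rings), so the C5–C10 bond forms and the vinyl anion is protonated to enoate 12, whose double-bond geometry equilibrates under the base until C8 lies cis to C5. γ-Deprotonation of the isobutenyl ketone then gives a dienolate whose α-carbon C7 attacks the ester carbon C8 (6-exo-trig Dieckmann closure, ring B), methoxide is expelled and the product is held as its stabilised enolate, which drives both equilibria forward. The closest known reaction type is the KOtBu-mediated consecutive Michael–Claisen synthesis of 4,4-disubstituted cyclohexane-1,3-diones from methyl sec-alkyl ketones and unsaturated esters, here run intramolecularly on an alkynoate with an enone as the donor. The new quaternary centre C5 is controlled by C4: allylic 1,3-strain places the C4–H bond in the enolate plane, the tether through C3 brings C10 to the face opposite the C4 methyl group, and the two methyl groups should end up cis (5R). The step needs C5 over γ regioselectivity (secured by ring size), a Z enoate (secured by base equilibration and the irreversible closure) and facial selectivity at C5 (secured by the C4 stereocentre, with the silyloxy group equatorial in a chair-like transition state).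

Step 9
Reactants: 13 (4aR,5R,6R)-6-[(tert-butyldimethylsilyl)oxy]-4a,5-dimethyl-3-(prop-1-en-2-yl)-4a,5,6,7-tetrahydronaphthalene-2,4(3H,8H)-dione
Product: 14 (7R,8R,8aR)-7-[(tert-butyldimethylsilyl)oxy]-3-methoxy-8,8a-dimethyl-2-(prop-1-en-2-yl)-6,7,8,8a-tetrahydronaphthalen-1(5H)-one
Conditions: TMSCHN2, MeOH–toluene, 0 °C
Reagents that add atoms: (trimethylsilyl)diazomethane (C[Si](C)(C)C=[N+]=[N-])
Why: O-Methylation of the vinylogous acid by the diazoalkane should take place at the more accessible enol oxygen on C8 (the C6 oxygen is flanked by quaternary C5), as in the etherification of 2,4,4-trisubstituted cyclohexane-1,3-diones.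

Step 10
Reactants: 14 (7R,8R,8aR)-7-[(tert-butyldimethylsilyl)oxy]-3-methoxy-8,8a-dimethyl-2-(prop-1-en-2-yl)-6,7,8,8a-tetrahydronaphthalen-1(5H)-one
Product: 17 (4aR,5R,6R)-6-hydroxy-4a,5-dimethyl-3-(prop-1-en-2-yl)-5,6,7,8-tetrahydronaphthalen-2(4aH)-one, via allylic alcohol 15 (not isolated), via silyl dienone 16 (not isolated)
Conditions: LiAlH4, Et2O, 0 °C; EtOAc quench; then 48% aq HF, MeCN, 0 °C to rt
Reagents that add atoms: water (O)
Why: Stork–Danheiser transposition: 1,2-hydride reduction of the C6 carbonyl, then acid ionisation of the allylic alcohol to a methoxyallyl cation and attack of water at C8 should unveil the C8 ketone and the C6=C7 double bond, while HF removes the silyl group in the same flask.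

Step 11
Reactants: 17 (4aR,5R,6R)-6-hydroxy-4a,5-dimethyl-3-(prop-1-en-2-yl)-5,6,7,8-tetrahydronaphthalen-2(4aH)-one
Product: 19 (4aR,5R,6R)-6-hydroxy-3-(2-hydroxypropan-2-yl)-4a,5-dimethyl-5,6,7,8-tetrahydronaphthalen-2(4aH)-one, via organomercurial 18 (not isolated)
Conditions: Hg(OAc)2, THF–H2O, rt; then NaBH4, 3 M NaOH, 0 °C
Reagents that add atoms: water (O)
Why: Markovnikov oxymercuration–demercuration should hydrate only the electron-rich 1,1-disubstituted isopropenyl group (both ring double bonds are electron-poor enones) and place the hydroxyl on C11.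

Step 12
Reactants: 20 prop-2-yn-1-ol
Product: 21 (2Z)-3-iodo-2-methylprop-2-en-1-ol
Conditions: MeMgBr (2.5 equiv), CuI (10 mol %), THF, −10 °C to rt; then I2, −78 to 0 °C
Reagents that add atoms: methylmagnesium bromide (C[Mg]Br); iodine (II)
Why: Hydroxyl-directed, CuI-catalysed anti carbomagnesiation places methyl on the internal carbon and magnesium cis to the CH2O group in a five-membered chelate, and iodinolysis with retention should give the Z vinyl iodide.

Step 13
Reactants: 21 (2Z)-3-iodo-2-methylprop-2-en-1-ol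
Product: 22 (2Z)-3-iodo-2-methylprop-2-enoic acid
Conditions: TEMPO (cat.), PhI(OAc)2, MeCN–H2O, rt
Reagents that add atoms: water (O)
Why: Nitroxyl-catalysed oxidation with the hypervalent iodine reagent in aqueous acetonitrile takes the allylic alcohol through the aldehyde hydrate to the acid without touching the vinyl iodide geometry.

Step 14
Reactants: 22 (2Z)-3-iodo-2-methylprop-2-enoic acid
Product: 23 (2Z)-2-methyl-3-(methylsulfanyl)prop-2-enoic acid
Conditions: NaSMe (2.2 equiv), CuI (10 mol %), DMF, 60 °C; then 1 M HCl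
Reagents that add atoms: sodium methanethiolate ([Na+].[S-]C)
Why: Copper-catalysed C–S coupling (Ullmann type) of the vinyl iodide with thiolate proceeds with retention, which should keep sulfur cis to the carboxyl group (Z).

Step 15
Reactants: 19 (4aR,5R,6R)-6-hydroxy-3-(2-hydroxypropan-2-yl)-4a,5-dimethyl-5,6,7,8-tetrahydronaphthalen-2(4aH)-one; 23 (2Z)-2-methyl-3-(methylsulfanyl)prop-2-enoic acid
Product: 24 (1R,2R,8aR)-7-(2-hydroxypropan-2-yl)-1,8a-dimethyl-6-oxo-1,2,3,4,6,8a-hexahydronaphthalen-2-yl (2Z)-2-methyl-3-(methylsulfanyl)prop-2-enoate (CNP0150028.1)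
Conditions: DCC, DMAP (cat.), CH2Cl2, 0 °C to rt
Reagents that add atoms: none
Why: Steglich esterification should acylate the secondary C3 hydroxyl selectively, since the tertiary C11 hydroxyl is too hindered to react with the activated acid.

Compound list

1 | pent-4-ynal | C#CCCC=O | starting material
2 | (4S)-4-benzyl-3-propanoyl-1,3-oxazolidin-2-one | CCC(=O)N1[C@@H](Cc2ccccc2)COC1=O | starting material
3 | (4S)-4-benzyl-3-[(2S,3R)-3-hydroxy-2-methylhept-6-ynoyl]-1,3-oxazolidin-2-one | C#CCC[C@@H](O)[C@H](C)C(=O)N1[C@@H](Cc2ccccc2)COC1=O | intermediate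
4 | (2S,3R)-3-hydroxy-N-methoxy-N,2-dimethylhept-6-ynamide | C#CCC[C@@H](O)[C@H](C)C(=O)N(C)OC | intermediate
5 | (2S,3R)-3-[(tert-butyldimethylsilyl)oxy]-N-methoxy-N,2-dimethylhept-6-ynamide | C#CCC[C@@H](O[Si](C)(C)C(C)(C)C)[C@H](C)C(=O)N(C)OC | intermediate
6 | (3S,4R)-4-[(tert-butyldimethylsilyl)oxy]-3-methyloct-7-yn-2-one | C#CCC[C@@H](O[Si](C)(C)C(C)(C)C)[C@H](C)C(C)=O | intermediate
7 | (3R,4R)-4-[(tert-butyldimethylsilyl)oxy]-1-methoxy-2,3-dimethyloct-1-en-7-yne (E/Z mixture, not isolated) | C#CCC[C@@H](O[Si](C)(C)C(C)(C)C)[C@H](C)C(C)=COC | intermediate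
8 | (3R,4R)-4-[(tert-butyldimethylsilyl)oxy]-2,3-dimethyloct-7-ynal (C2 epimers) | C#CCC[C@@H](O[Si](C)(C)C(C)(C)C)[C@H](C)C(C)C=O | intermediate
9 | bromomagnesium (6R,7R)-7-[(tert-butyldimethylsilyl)oxy]-2,5,6-trimethylundec-2-en-10-yn-4-olate (not isolated) | C#CCC[C@@H](O[Si](C)(C)C(C)(C)C)[C@H](C)C(C)C(O[Mg]Br)C=C(C)C | intermediate
10 | (6R,7R)-7-[(tert-butyldimethylsilyl)oxy]-2,5,6-trimethylundec-2-en-10-yn-4-one (C5 epimers) | C#CCC[C@@H](O[Si](C)(C)C(C)(C)C)[C@H](C)C(C)C(=O)C=C(C)C | intermediate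
11 | methyl (6R,7R)-6-[(tert-butyldimethylsilyl)oxy]-7,8,11-trimethyl-9-oxododec-10-en-2-ynoate (C8 epimers) | COC(=O)C#CCC[C@@H](O[Si](C)(C)C(C)(C)C)[C@H](C)C(C)C(=O)C=C(C)C | intermediate
12 | methyl (2Z)-2-[(2R,3R,4R)-4-[(tert-butyldimethylsilyl)oxy]-2,3-dimethyl-2-(3-methylbut-2-enoyl)cyclohexylidene]acetate (not isolated) | CC(C)(C)[Si](C)(C)O[C@@H]1CC/C(=C/C(=O)OC)[C@](C)(C(=O)C=C(C)C)[C@H]1C | intermediate
13 | (4aR,5R,6R)-6-[(tert-butyldimethylsilyl)oxy]-4a,5-dimethyl-3-(prop-1-en-2-yl)-4a,5,6,7-tetrahydronaphthalene-2,4(3H,8H)-dione | CC(C)(C)[Si](C)(C)O[C@@H]1CCC2=CC(=O)C(C(C)=C)C(=O)[C@]2(C)[C@H]1C | intermediate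
14 | (7R,8R,8aR)-7-[(tert-butyldimethylsilyl)oxy]-3-methoxy-8,8a-dimethyl-2-(prop-1-en-2-yl)-6,7,8,8a-tetrahydronaphthalen-1(5H)-one | CC(C)(C)[Si](C)(C)O[C@@H]1CCC2=CC(OC)=C(C(C)=C)C(=O)[C@]2(C)[C@H]1C | intermediate
15 | (7R,8R,8aR)-7-[(tert-butyldimethylsilyl)oxy]-3-methoxy-8,8a-dimethyl-2-(prop-1-en-2-yl)-1,5,6,7,8,8a-hexahydronaphthalen-1-ol (C1 epimers, not isolated) | CC(C)(C)[Si](C)(C)O[C@@H]1CCC2=CC(OC)=C(C(C)=C)C(O)[C@]2(C)[C@H]1C | intermediate
16 | (4aR,5R,6R)-6-[(tert-butyldimethylsilyl)oxy]-4a,5-dimethyl-3-(prop-1-en-2-yl)-5,6,7,8-tetrahydronaphthalen-2(4aH)-one (not isolated) | CC(C)(C)[Si](C)(C)O[C@@H]1CCC2=CC(=O)C(C(C)=C)=C[C@]2(C)[C@H]1C | intermediate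
17 | (4aR,5R,6R)-6-hydroxy-4a,5-dimethyl-3-(prop-1-en-2-yl)-5,6,7,8-tetrahydronaphthalen-2(4aH)-one | O[C@@H]1CCC2=CC(=O)C(C(C)=C)=C[C@]2(C)[C@H]1C | intermediate
18 | acetoxymercurio adduct of 17 carrying HgOAc on the terminal carbon and OH on C11 (not isolated) | O[C@@H]1CCC2=CC(=O)C(C(C)(O)C[Hg]OC(C)=O)=C[C@]2(C)[C@H]1C | intermediate
19 | (4aR,5R,6R)-6-hydroxy-3-(2-hydroxypropan-2-yl)-4a,5-dimethyl-5,6,7,8-tetrahydronaphthalen-2(4aH)-one | O[C@@H]1CCC2=CC(=O)C(C(C)(C)O)=C[C@]2(C)[C@H]1C | intermediate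
20 | prop-2-yn-1-ol | C#CCO | starting material
21 | (2Z)-3-iodo-2-methylprop-2-en-1-ol | I/C=C(/C)CO | intermediate
22 | (2Z)-3-iodo-2-methylprop-2-enoic acid | I/C=C(/C)C(=O)O | intermediate
23 | (2Z)-2-methyl-3-(methylsulfanyl)prop-2-enoic acid | CS/C=C(/C)C(=O)O | intermediate
24 | (1R,2R,8aR)-7-(2-hydroxypropan-2-yl)-1,8a-dimethyl-6-oxo-1,2,3,4,6,8a-hexahydronaphthalen-2-yl (2Z)-2-methyl-3-(methylsulfanyl)prop-2-enoate | CS/C=C(/C)C(=O)O[C@@H]1CCC2=CC(=O)C(C(C)(C)O)=C[C@]2(C)[C@H]1C | target

Total step count: 15. Longest linear sequence: 12 steps (steps 1–11 and 15).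

Steps most likely to fail

Step 8. Under the equilibrating base the isobutenyl ketone may rest as its through-conjugated γ-dienolate. Intermolecular conjugate addition and base-induced isomerisation of the ynoate could then outrun cyclisation through the C5 enolate, or the dienolate could fail to acylate at C7. The fallback sets out from aldehyde 8 and returns at vinylogous ester 14. Addition of MeMgBr gives the bromomagnesium alkoxide F1, and oxidation in the same flask with 1,1'-(azodicarbonyl)dipiperidine gives the saturated methyl ketone (4R,5R)-5-[(tert-butyldimethylsilyl)oxy]-3,4-dimethylnon-8-yn-2-one F2. Methoxycarbonylation as in step 7 gives methyl (6R,7R)-6-[(tert-butyldimethylsilyl)oxy]-7,8-dimethyl-9-oxodec-2-ynoate F3. KOtBu in THF then runs the same two ring closures on a methyl sec-alkyl ketone, the substrate class on which the consecutive Michael–Claisen reaction is established, through the monocyclic acetyl enoate F4 to the bicyclic dione F5. O-Methylation with TMSCHN2 gives the vinylogous ester F6, and NBS in CH2Cl2 at 0 °C brominates C7 to the bromo vinylogous ester F7. Suzuki–Miyaura coupling with isopropenylboronic acid pinacol ester (Pd(dppf)Cl2, K3PO4, dioxane–water, 60 °C) attaches the three-carbon unit and reaches 14.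

Step 11. Electrophilic mercuration may be slow on the cross-conjugated isopropenyl group, the borohydride used for demercuration may reduce the dienone carbonyl, and the 2-alkenyl dienone may dimerise before it is hydrated. The fallback sets out from 17 and returns at 19. Conjugate reduction at the less hindered β-carbon C6 with Li(s-Bu)3BH (THF, −78 °C) gives the deconjugated ketone F8, which NaOMe in MeOH moves into conjugation as the isopropylidene enone F9. A Schenck ene reaction with singlet oxygen (O2, tetraphenylporphyrin, visible light, CH2Cl2, 0 °C) should abstract a C6 hydrogen, the group geminal to the carbonyl on the alkene, and give the tertiary allylic hydroperoxide F10 with the C6=C7 double bond in place. PPh3 reduces F10 to 19.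

Step 9. Alkylation at the more hindered enol oxygen on C6, or at carbon C7, would give isomers that lead to the transposed dienone after step 10. The fallback sets out from 13 and returns at 17. Condensation with pyrrolidine (benzene, reflux, water removal) is reversible and should settle on the vinylogous amide F11 at the less hindered C8 carbonyl. LiAlH4 (THF, 0 °C) reduces the C6 carbonyl to the amino alcohol F12, and 48% aq HF in MeCN hydrolyses it with loss of the C6 oxygen, through silyl dienone 16, to 17.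

Further compounds

F1 | step 8 | bromomagnesium (4R,5R)-5-[(tert-butyldimethylsilyl)oxy]-3,4-dimethylnon-8-yn-2-olate (not isolated) | C#CCC[C@@H](O[Si](C)(C)C(C)(C)C)[C@H](C)C(C)C(C)O[Mg]Br
F2 | step 8 | (4R,5R)-5-[(tert-butyldimethylsilyl)oxy]-3,4-dimethylnon-8-yn-2-one (C3 epimers) | C#CCC[C@@H](O[Si](C)(C)C(C)(C)C)[C@H](C)C(C)C(C)=O
F3 | step 8 | methyl (6R,7R)-6-[(tert-butyldimethylsilyl)oxy]-7,8-dimethyl-9-oxodec-2-ynoate (C8 epimers) | COC(=O)C#CCC[C@@H](O[Si](C)(C)C(C)(C)C)[C@H](C)C(C)C(C)=O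
F4 | step 8 | methyl (2Z)-2-[(2R,3R,4R)-2-acetyl-4-[(tert-butyldimethylsilyl)oxy]-2,3-dimethylcyclohexylidene]acetate (not isolated) | CC(C)(C)[Si](C)(C)O[C@@H]1CC/C(=C/C(=O)OC)[C@](C)(C(C)=O)[C@H]1C
F5 | step 8 | (4aR,5R,6R)-6-[(tert-butyldimethylsilyl)oxy]-4a,5-dimethyl-4a,5,6,7-tetrahydronaphthalene-2,4(3H,8H)-dione | CC(C)(C)[Si](C)(C)O[C@@H]1CCC2=CC(=O)CC(=O)[C@]2(C)[C@H]1C
F6 | step 8 | (7R,8R,8aR)-7-[(tert-butyldimethylsilyl)oxy]-3-methoxy-8,8a-dimethyl-6,7,8,8a-tetrahydronaphthalen-1(5H)-one | CC(C)(C)[Si](C)(C)O[C@@H]1CCC2=CC(OC)=CC(=O)[C@]2(C)[C@H]1C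
F7 | step 8 | (7R,8R,8aR)-2-bromo-7-[(tert-butyldimethylsilyl)oxy]-3-methoxy-8,8a-dimethyl-6,7,8,8a-tetrahydronaphthalen-1(5H)-one | CC(C)(C)[Si](C)(C)O[C@@H]1CCC2=CC(OC)=C(Br)C(=O)[C@]2(C)[C@H]1C
F8 | step 11 | (4aR,5R,6R)-6-hydroxy-4a,5-dimethyl-3-(prop-1-en-2-yl)-4,4a,5,6,7,8-hexahydronaphthalen-2(3H)-one (C3 epimers, not isolated) | O[C@@H]1CCC2=CC(=O)C(C(C)=C)C[C@]2(C)[C@H]1C
F9 | step 11 | (4aR,5R,6R)-6-hydroxy-4a,5-dimethyl-3-(propan-2-ylidene)-4,4a,5,6,7,8-hexahydronaphthalen-2(3H)-one | O[C@@H]1CCC2=CC(=O)C(=C(C)C)C[C@]2(C)[C@H]1C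
F10 | step 11 | (4aR,5R,6R)-3-(2-hydroperoxypropan-2-yl)-6-hydroxy-4a,5-dimethyl-5,6,7,8-tetrahydronaphthalen-2(4aH)-one | O[C@@H]1CCC2=CC(=O)C(C(C)(C)OO)=C[C@]2(C)[C@H]1C
F11 | step 9 | (7R,8R,8aR)-7-[(tert-butyldimethylsilyl)oxy]-8,8a-dimethyl-2-(prop-1-en-2-yl)-3-(pyrrolidin-1-yl)-6,7,8,8a-tetrahydronaphthalen-1(5H)-one | CC(C)(C)[Si](C)(C)O[C@@H]1CCC2=CC(N3CCCC3)=C(C(C)=C)C(=O)[C@]2(C)[C@H]1C
F12 | step 9 | (7R,8R,8aR)-7-[(tert-butyldimethylsilyl)oxy]-8,8a-dimethyl-2-(prop-1-en-2-yl)-3-(pyrrolidin-1-yl)-1,5,6,7,8,8a-hexahydronaphthalen-1-ol (C1 epimers, not isolated) | CC(C)(C)[Si](C)(C)O[C@@H]1CCC2=CC(N3CCCC3)=C(C(C)=C)C(O)[C@]2(C)[C@H]1C
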